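**Retrosynthetic overview**
1. Target 10 ← tri-O-methyl macrocycle 9 by global O-demethylation.
2. 9 ← open-chain phenol 6 by closing the 20-membered ring at the diaryl ether C–O bond: the ring A C–H meta to both substituents is borylated and joined to the ring B phenol oxygen (proposed new telescoped step).
3. 6 ← terminal alkene 3 + bromophenol 4 (hydroboration, then B-alkyl Suzuki–Miyaura coupling).
4. 3 ← benzyl Grignard reagent 1 + bromoalkene 2 (copper-catalysed sp3–sp3 coupling).
5. Ring order: both benzene rings are bought; the only ring formed is the macrocycle (step 3).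

Assumption: the target has no stereocentre, and the 20-membered ring is too loose for a stable chiral plane, so the compound is achiral and no enantiocontrol is needed.

**Step 1**
Reactants: 1 3-methoxybenzylmagnesium chloride (commercial THF solution); 2 11-bromoundec-1-ene
Product: 3 1-(dodec-11-en-1-yl)-3-methoxybenzene
Conditions: Li2CuCl4 (3 mol%), THF, −10 °C to rt
Reagents that add atoms: none
Why: Kochi-type copper-catalysed cross-coupling of a benzylic Grignard reagent with a primary alkyl bromide is fast and leaves the terminal alkene and the aryl methyl ether untouched.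

**Step 2**
Reactants: 3 1-(dodec-11-en-1-yl)-3-methoxybenzene; 4 4-bromo-2,6-dimethoxyphenol
Product: 6 2,6-dimethoxy-4-[12-(3-methoxyphenyl)dodecyl]phenol, via B-alkyl-9-BBN adduct 5 (not isolated)
Conditions: 9-BBN (1.2 equiv), THF, 0 °C to rt; then 4, Pd(OAc)2 (3 mol%), SPhos (6 mol%), K3PO4 (3 equiv), THF/H2O, 65 °C
Reagents that add atoms: 9-borabicyclo[3.3.1]nonane (9-BBN), B1C2CCCC1CCC2 (its atoms are carried by 5 only and leave in the coupling)
Why: anti-Markovnikov hydroboration of the terminal alkene followed by B-alkyl Suzuki–Miyaura coupling; the SPhos-ligated zerovalent palladium catalyst inserts into electron-rich aryl bromides, so the free phenol should not need protection.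

**Step 3**
Reactants: 6 2,6-dimethoxy-4-[12-(3-methoxyphenyl)dodecyl]phenol
Product: 9 tri-O-methyl macrocycle (trimethyl ether of the target; ring A 1-alkyl-3-methoxy-5-aryloxybenzene; ring B 4-alkyl-2,6-dimethoxyphenyl ether; rings joined by one ether oxygen plus a (CH2)12 chain), via O-Bpin aryl borate 7 (not isolated), via bis-boryl compound 8 (not isolated)
Conditions: HBpin (2.5 equiv), [Ir(OMe)(cod)]2 (2 mol%), dtbpy (4 mol%), THF, rt then 80 °C; evaporate; then slow addition (12 h) to Cu(OAc)2 (3 equiv), Et3N (5 equiv), 4 Å MS, MeCN, 70 °C, argon, 2 mM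
Reagents that add atoms: pinacolborane (HBpin), B1OC(C)(C)C(C)(C)O1 (its boryl groups are carried by 7 and 8 only and are gone in 9)
Why: Proposed new method: a telescoped, macrocyclising formal meta-C–H aryloxylation. HBpin first caps the phenol as the O–Bpin ester 7 (H2 evolves), and the iridium/dtbpy boryl catalyst then borylates the only aryl C–H without an ortho neighbour, ring A C5 (meta to chain and OMe), giving 8. Divalent copper acetate then takes the aryl group from C–Bpin and the aryloxide from the labile O–Bpin; a second Cu(OAc)2 oxidises this to an aryl(aryloxy) trivalent copper species, which reductively eliminates the diaryl ether, with high dilution favouring ring closure and argon protecting the p-alkyl-2,6-dimethoxyphenol from aerobic oxidation. The closest known reaction types are the intermolecular one-pot iridium C–H borylation/Chan–Evans–Lam etherification and the Chan–Evans–Lam macrocyclisation of preformed arylboronic acids; closing a macrocycle directly from an arene C–H bond, with the hindered phenol delivered as its borate ester, has not been shown.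

**Step 4**
Reactants: 9 tri-O-methyl macrocycle
Product: 10 target macrocycle CNP0314249.0 (the triol)
Conditions: BBr3 (6 equiv), CH2Cl2, −78 °C to rt; then ice-water
Reagents that add atoms: none
Why: Lewis-acid cleavage of aryl methyl ethers (BBr3 demethylation) removes all three methyl groups, while diaryl ethers are inert to BBr3, so the macrocycle stays intact.

**Compound list**
1 | 3-methoxybenzylmagnesium chloride | COc1cccc(C[Mg]Cl)c1 | starting material
2 | 11-bromoundec-1-ene | C=CCCCCCCCCCBr | starting material
3 | 1-(dodec-11-en-1-yl)-3-methoxybenzene | COc1cccc(CCCCCCCCCCC=C)c1 | intermediate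
4 | 4-bromo-2,6-dimethoxyphenol | COc1cc(Br)cc(OC)c1O | starting material
5 | 9-[12-(3-methoxyphenyl)dodecyl]-9-borabicyclo[3.3.1]nonane | COc1cccc(CCCCCCCCCCCCB2C3CCCC2CCC3)c1 | intermediate
6 | 2,6-dimethoxy-4-[12-(3-methoxyphenyl)dodecyl]phenol | COc1cccc(CCCCCCCCCCCCc2cc(OC)c(O)c(OC)c2)c1 | intermediate
7 | 2-{2,6-dimethoxy-4-[12-(3-methoxyphenyl)dodecyl]phenoxy}-4,4,5,5-tetramethyl-1,3,2-dioxaborolane | COc1cccc(CCCCCCCCCCCCc2cc(OC)c(OB3OC(C)(C)C(C)(C)O3)c(OC)c2)c1 | intermediate
8 | O-Bpin ester of 6 that also carries a Bpin group on ring A at C5 (meta to chain and OMe) | COc1cc(CCCCCCCCCCCCc2cc(OC)c(OB3OC(C)(C)C(C)(C)O3)c(OC)c2)cc(c1)B1OC(C)(C)C(C)(C)O1 | intermediate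
9 | tri-O-methyl ether of the target (20-membered meta,para-bridged diaryl ether macrocycle) | COc1cc2cc(c1)Oc1c(OC)cc(cc1OC)CCCCCCCCCCCC2 | intermediate
10 | target: ring A 3-hydroxy-5-alkylphenyl ether; ring B 2,6-dihydroxy-4-alkylphenyl ether; (CH2)12 bridge; achiral | Oc1cc2cc(c1)Oc1c(O)cc(cc1O)CCCCCCCCCCCC2 | target

**Totals**
Total step count: 4. Longest linear sequence: 4 (1 → 3 → 6 → 9 → 10).

**Three steps most likely to fail, with fallbacks**

Step 3 (the proposed new step). The main risks are slow transmetalation of the pinacol boronate, protodeboronation and oligomerisation. The fallback uses only known chemistry and puts the halide in place before an Ullmann ring closure of the same C–O bond. It sets out from 2. Magnesium in THF turns 2 into undec-10-en-1-ylmagnesium bromide F1. Li2CuCl4-catalysed coupling of F1 with commercial 1-bromo-3-(bromomethyl)-5-methoxybenzene, in which only the benzylic bromide reacts, gives 1-bromo-3-(dodec-11-en-1-yl)-5-methoxybenzene F2. Cross-metathesis of F2 with commercial 2,6-dimethoxy-4-vinylphenol (second-generation Grubbs catalyst RuCl2(=CHPh)(PCy3)(SIMes), CH2Cl2, 40 °C) gives 4-[(E)-12-(3-bromo-5-methoxyphenyl)dodec-1-en-1-yl]-2,6-dimethoxyphenol F3. Hydrogenation over RhCl(PPh3)3 saturates the alkene without touching the aryl bromide and gives 4-[12-(3-bromo-5-methoxyphenyl)dodecyl]-2,6-dimethoxyphenol F4. An intramolecular Ullmann diaryl ether synthesis (CuI, picolinic acid, K3PO4, DMSO, 90 °C, 2 mM) then closes the ring, and the fallback comes back to the route at 9.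

Step 2. The bromophenoxide may add to palladium too slowly, or the alkylborane may lose boron first. The fallback sets out from 3 and replaces the sp3–sp2 coupling by olefin metathesis. Cross-metathesis of 3 with commercial 2,6-dimethoxy-4-vinylphenol (second-generation Grubbs catalyst RuCl2(=CHPh)(PCy3)(SIMes), CH2Cl2, 40 °C) gives 2,6-dimethoxy-4-[(E)-12-(3-methoxyphenyl)dodec-1-en-1-yl]phenol F5. Hydrogenation (H2, palladium on carbon Pd/C, EtOAc) then brings the fallback back at 6.

Step 1. The benzylic Grignard reagent may homocouple, or the alkyl bromide may react sluggishly. The fallback sets out from 1 and replaces the alkylation by acylation and deoxygenation. Acylation of 1 with commercial undec-10-enoyl chloride (Fe(acac)3 3 mol%, THF, −78 °C) gives 1-(3-methoxyphenyl)dodec-11-en-2-one F6. Wolff–Kishner reduction under Huang-Minlon conditions (N2H4·H2O, KOH, diethylene glycol, 130 then 200 °C, under nitrogen) proceeds through the hydrazone of the ketone F7, formed in the flask, and comes back at 3.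

**Further compounds**
F1 | step 3 | undec-10-en-1-ylmagnesium bromide | C=CCCCCCCCCC[Mg]Br
F2 | step 3 | 1-bromo-3-(dodec-11-en-1-yl)-5-methoxybenzene | COc1cc(Br)cc(CCCCCCCCCCC=C)c1
F3 | step 3 | 4-[(E)-12-(3-bromo-5-methoxyphenyl)dodec-1-en-1-yl]-2,6-dimethoxyphenol | COc1cc(Br)cc(CCCCCCCCCC/C=C/c2cc(OC)c(O)c(OC)c2)c1
F4 | step 3 | 4-[12-(3-bromo-5-methoxyphenyl)dodecyl]-2,6-dimethoxyphenol | COc1cc(Br)cc(CCCCCCCCCCCCc2cc(OC)c(O)c(OC)c2)c1
F5 | step 2 | 2,6-dimethoxy-4-[(E)-12-(3-methoxyphenyl)dodec-1-en-1-yl]phenol | COc1cccc(CCCCCCCCCC/C=C/c2cc(OC)c(O)c(OC)c2)c1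
F6 | step 1 | 1-(3-methoxyphenyl)dodec-11-en-2-one | COc1cccc(CC(=O)CCCCCCCCC=C)c1
F7 | step 1 | hydrazone of 1-(3-methoxyphenyl)dodec-11-en-2-one | COc1cccc(CC(=NN)CCCCCCCCC=C)c1
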